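The easy step comes first. At 4.4 min the north-east flask, with twice the Ctl of the south flask, holds twice the Pdt: 18.9 mM against 9.4 mM. So the first rate follows [Ctl] to a power of about 1.01.

| setting | south | west | north-east | south-east |
|---|---|---|---|---|
| Sbt | 120 mM | 60.0 mM | 120 mM | 480 mM |
| Ptn | 300 mM | 240 mM | 300 mM | 300 mM |
| Ctl | 3.60 mM | 3.60 mM | 7.20 mM | 3.60 mM |
| time |  |  |  | 110 min |

| run | time / min | [Pdt] / mM |
|---|---|---|
| south run | 4.4 | 9.4 |
| south run | 8.4 | 17.8 |
| south run | 16 | 28.8 |
| south run | 30 | 45.0 |
| south run | 58 | 65.1 |
| south run | 110 | 78.3 |
| west run | 4.4 | 3.6 |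
| west run | 8.4 | 7.7 |
| west run | 16 | 13.6 |
| west run | 30 | 22.8 |
| west run | 58 | 31.5 |
| west run | 110 | 37.3 |
| north-east run | 4.4 | 18.9 |
| north-east run | 8.4 | 32.5 |
| north-east run | 16 | 51.6 |
| north-east run | 30 | 72.9 |
| north-east run | 58 | 93.6 |
| north-east run | 110 | 104.1 |

(each reading ± 0.6 mM)

- the power of [Ctl] that the first rate follows, about the charge of the south run; measure it at two percent of Sbt made into Pdt
- the west run starts with 60.0 mM less of Sbt and of Ptn than the south run, and with no Pdt. Compared where both hold the same amount of Sbt, once fifteen percent of what the west run was charged with has turned into Pdt, is the west run faster, slower or alike (within a tenth)?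
- Pdt in the south-east run at 110 min, as a share of the Sbt charged

- Overall: Sbt + Ptn -> Pdt, with Ctl as catalyst.
- Constant volume, constant temperature.
- A reading of a species includes what of it is bound.
- An order is taken over about fifteen percent of the charge, up and down.

In the middle of a run, watch the age of the flask. The west flask is charged as the south flask should stand after 60.0 mM has turned, so equal Sbt ought to mean equal rate. It does not. Between 4.4 min and 16 min the west flask averages 51.4 mM of Sbt and makes Pdt at 0.862 mM min⁻¹. Between 58 min and 110 min the south flask averages 48.3 mM and makes 0.254 mM min⁻¹. So I answer that the west flask is faster. The two spans lie 73.8 min apart in age, and the logarithm of the rate ratio over that gap gives 0.0166 min⁻¹, my fade constant: the fraction of the rate lost per minute at fixed amounts.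

Looking to the end of the south-east run, Ptn is the limiting reagent, its charge of 300 mM standing below the charge of 480 mM of Sbt. I cannot tell from these readings whether Ctl or Ptn fades, so for the south-east run I reckon the harsher case, in which lost Ptn makes no Pdt. Ptn vanishes at the fade constant, while Sbt, crudely held at its charge, draws Ptn into Pdt in pseudo-first-order fashion at 0.0285 min⁻¹, scaled from the first south rate. That gives 188 mM of Pdt by 110 min, so my share is 39.2%.

The forecast gives 1, faster and 47%, holding that “the catalyst is dying”, and its share stands above mine.

The flask gives a power of 1.0, a west flask that is faster by a ratio of 2.4, and a share of 37.4%.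

    Ctl + Sbt ⇌ Ctl.Sbt (21.30 L mol⁻¹ min⁻¹, 6.060 min⁻¹)
    Ctl.Sbt + Ptn → Pdt + Ctl (10.20 L mol⁻¹ min⁻¹)
    Ctl → Q (0.006540 min⁻¹)
    Ptn → Z (0.009840 min⁻¹)

The south-east share stands this low because Ptn passes into Z: without that step the run gives 49.9% against 37.4%. The passing of Ctl into Q is not the reason: without it the south-east run gives 39.3%. The fade constant also carries to the north-east run. If each minute counts by the rate it still has, twice the Ctl needs half the counted time of the south run. In the south run, the Pdt made comes to half of the charge at 48.6 min. That predicts 19.5 min for the same mark of Pdt in the north-east run, which stores 20.5 min.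

(All runs were computed with constants of no real substance; the scatter is artificial.)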